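## Retrosynthetic overview

1. Target 18 comes from desilylation of 17, which comes from catalyst-controlled transfer hydrogenation of the C4' ketone of dimer 16 (sets the cis C3'/C4' pair).
2. Key disconnection in 16 is the benzylic C4–O(aryl) bond: the C4 benzylic radical of lactone 12 is captured by a copper aryloxide released from aryl acetate 15 (sets C4 trans to the C3 methyl).
3. Both 12 and 15 come from one monomer, lactone 11 (bis-silylation, or acetylation/silylation followed by benzylic oxidation).
4. In 11 the benzene ring is formed first (Diels–Alder/aromatisation of ynoate 3 with siloxydiene 7), the lactone ring second (lactonisation); the two bicyclic halves are joined last.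
5. 3 comes from methyl propiolate and (R)-propylene oxide (source of C3 and C3'); 7 comes from methyl methoxyacetate and N-methoxy-N-methylacetamide.

Assumption: isochroman-1-one numbering is used, primed locants denote the half with the free C4 hydroxyl, and partial epimerisation of C3 in dione 15 is tolerated because step 9 re-equilibrates and fixes that centre.

## Route

Step 1
Reactants: 1 methyl propiolate; 2 (R)-propylene oxide
Product: 3 methyl (5R)-5-hydroxyhex-2-ynoate
Conditions: n-BuLi, THF, −78 °C; BF3·OEt2; then 2, −78 °C; aqueous work-up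
Reagents that add atoms: none
Why: The lithium acetylide opens the BF3-activated epoxide at its unsubstituted carbon (Yamaguchi–Hirao alkynylation), so the stereocentre of 2 is untouched and stays R.

Step 2
Reactants: 4 methyl methoxyacetate; 5 N-methoxy-N-methylacetamide
Product: 6 methyl 2-methoxy-3-oxobutanoate (racemic)
Conditions: LiN(iPr)2 (1.1 equiv), THF, −78 °C; then 5, −78 to −20 °C; H2O
Reagents that add atoms: none
Why: The lithium ester enolate is C-acylated by the Weinreb amide through a stable chelated tetrahedral adduct (crossed Claisen-type acylation), and the new α-stereocentre is irrelevant because it is destroyed in step 3.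

Step 3
Reactants: 6 methyl 2-methoxy-3-oxobutanoate
Product: 7 1,2-dimethoxy-1,3-bis(trimethylsilyloxy)buta-1,3-diene
Conditions: Me3SiOTf (2.2 equiv), Et3N (2.5 equiv), Et2O, 0 °C to rt; used crude
Reagents that add atoms: trimethylsilyl trifluoromethanesulfonate, C[Si](C)(C)OS(=O)(=O)C(F)(F)F
Why: Double O-silylation of the β-keto ester with a silyl triflate and amine base gives the Chan-type 1,3-bis(silyloxy)diene (silyl enol ether and silyl ketene acetal formation), with no stereocentre involved.

Step 4
Reactants: 3 methyl (5R)-5-hydroxyhex-2-ynoate; 7 1,2-dimethoxy-1,3-bis(trimethylsilyloxy)buta-1,3-diene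
Product: 11 (3R)-6,8-dihydroxy-7-methoxy-3-methylisochroman-1-one, via silyl ether 8 (not isolated), via cycloadduct 9 (not isolated), via hydroxy ester 10 (not isolated)
Conditions: Me3SiCl, imidazole, CH2Cl2, 0 °C, filter, concentrate; then 7 (1.5 equiv), PhMe, 120 °C, sealed tube; then 1 M HCl, THF, rt; then TsOH·H2O (cat.), PhMe, 80 °C
Reagents that add atoms: none
Why: In the Diels–Alder reaction the nucleophilic CH2 terminus of the diene bonds to the β-carbon of the ynoate so the ketene-acetal carbon ends up next to the ester carbon, loss of methanol aromatises the adduct, and acid removes the silyl groups and closes the six-membered lactone, leaving the R centre from 2 untouched.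

Step 5
Reactants: 11 (3R)-6,8-dihydroxy-7-methoxy-3-methylisochroman-1-one
Product: 12 (3R)-6,8-bis(tert-butyldimethylsilyloxy)-7-methoxy-3-methylisochroman-1-one
Conditions: tBuMe2SiOTf (2.5 equiv), 2,6-lutidine, CH2Cl2, 0 °C to rt
Reagents that add atoms: tert-butyldimethylsilyl trifluoromethanesulfonate, CC(C)(C)[Si](C)(C)OS(=O)(=O)C(F)(F)F
Why: The silyl triflate silylates both phenols, including the hydrogen-bonded 8-OH (O-silylation), giving ethers that are neither acyl donors nor good hydrogen-atom donors in step 8.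

Step 6
Reactants: 11 (3R)-6,8-dihydroxy-7-methoxy-3-methylisochroman-1-one
Product: 14 (3R)-8-(tert-butyldimethylsilyloxy)-7-methoxy-3-methyl-1-oxoisochroman-6-yl acetate, via monoacetate 13 (not isolated)
Conditions: Ac2O (1.05 equiv), 2,6-lutidine, DMAP (5 mol%), CH2Cl2, −20 °C; then tBuMe2SiOTf (2.5 equiv), 0 °C to rt
Reagents that add atoms: acetic anhydride, CC(=O)OC(C)=O; tert-butyldimethylsilyl trifluoromethanesulfonate, CC(C)(C)[Si](C)(C)OS(=O)(=O)C(F)(F)F
Why: The free 6-OH is acetylated much faster than the carbonyl-chelated 8-OH (chemoselective O-acylation), and the silyl triflate then caps the 8-OH (O-silylation), which marks O6 alone as the latent aryloxide.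

Step 7
Reactants: 14 (3R)-8-(tert-butyldimethylsilyloxy)-7-methoxy-3-methyl-1-oxoisochroman-6-yl acetate
Product: 15 (3R)-8-(tert-butyldimethylsilyloxy)-7-methoxy-3-methyl-1,4-dioxoisochroman-6-yl acetate
Conditions: tBuOOH (5.5 M in decane, 5 equiv), Rh2(caprolactamate)4 (1 mol%), ClCH2CH2Cl, 40 °C
Reagents that add atoms: tert-butyl hydroperoxide, CC(C)(C)OO
Why: tert-Butylperoxyl radicals abstract hydrogen from the secondary benzylic C4 position, the most reactive C–H bond, and the mixed peroxide collapses to the ketone (radical benzylic C–H oxidation), with any erosion at C3 corrected in step 9.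

Step 8
Reactants: 12 (3R)-6,8-bis(tert-butyldimethylsilyloxy)-7-methoxy-3-methylisochroman-1-one; 15 (3R)-8-(tert-butyldimethylsilyloxy)-7-methoxy-3-methyl-1,4-dioxoisochroman-6-yl acetate
Product: 16 (3R,4S)-6,8-bis(tert-butyldimethylsilyloxy)-4-{[(3R)-8-(tert-butyldimethylsilyloxy)-7-methoxy-3-methyl-1,4-dioxoisochroman-6-yl]oxy}-7-methoxy-3-methylisochroman-1-one
Conditions: 12 (4 equiv, excess recovered), 15 (1 equiv), [HC(CMeN(2,6-Cl2C6H3))2]Cu (10 mol%, from CuOtBu and the free diketimine), tBuOOtBu (1.5 equiv), PhCl, 90 °C, 24 h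
Reagents that add atoms: none
Why: Proposed new method: tert-butoxyl radical from tBuOOtBu abstracts a hydrogen atom from the secondary benzylic C4–H2 of 12 (in fourfold excess so that it outcompetes all other C–H bonds), the divalent-copper tert-butoxide is transacylated by aryl acetate 15 to a divalent-copper aryloxide that captures the C4 radical and forms the C4–O bond with return of monovalent copper, and this bulky aryloxide approaches the planar radical on the face opposite the C3 methyl so the new C4 centre is S (trans); the closest known reaction is the copper β-diketiminate/tBuOOtBu C–H etherification of simple benzylic hydrocarbons with aryl acetates (a Kharasch–Sosnovsky-type radical relay), extended here to a functionalised lactone as the C–H partner.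

Step 9
Reactants: 16 the dimeric ketone from step 8
Product: 17 (3R,4S)-6,8-bis(tert-butyldimethylsilyloxy)-4-{[(3R,4R)-8-(tert-butyldimethylsilyloxy)-4-hydroxy-7-methoxy-3-methyl-1-oxoisochroman-6-yl]oxy}-7-methoxy-3-methylisochroman-1-one
Conditions: RuCl(p-cymene)[(S,S)-TsDPEN] (2 mol%), HCO2H/Et3N (5:2), CH2Cl2, 30 °C
Reagents that add atoms: none
Why: In this Noyori asymmetric transfer hydrogenation with dynamic kinetic resolution the (S,S) catalyst delivers hydride to the ketone face that gives 4'R, C3' equilibrates through its enol under the amine buffer, and hydride enters anti to the C3' methyl, so the cis (3'R,4'R) alcohol results.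

Step 10
Reactants: 17 the tris-silyl ether from step 9
Product: 18 (3R,4S)-6,8-dihydroxy-4-{[(3R,4R)-4,8-dihydroxy-7-methoxy-3-methyl-1-oxoisochroman-6-yl]oxy}-7-methoxy-3-methylisochroman-1-one (CNP0139537.4)
Conditions: HF·pyridine, THF/pyridine, 0 °C to rt
Reagents that add atoms: none
Why: Fluoride cleaves the three aryl Si–O bonds (desilylation) under mildly acidic conditions that spare the benzylic aryl ether and avoid base-induced translactonisation of the 4'-hydroxy lactone, and no stereocentre is touched.

## Compound list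

1 | methyl propiolate | C#CC(=O)OC | starting material
2 | (R)-propylene oxide | C[C@@H]1CO1 | starting material
3 | methyl (5R)-5-hydroxyhex-2-ynoate | C[C@@H](O)CC#CC(=O)OC | intermediate
4 | methyl methoxyacetate | COCC(=O)OC | starting material
5 | N-methoxy-N-methylacetamide | CC(=O)N(C)OC | starting material
6 | methyl 2-methoxy-3-oxobutanoate (racemic) | CC(=O)C(OC)C(=O)OC | intermediate
7 | 1,2-dimethoxy-1,3-bis(trimethylsilyloxy)buta-1,3-diene | C=C(O[Si](C)(C)C)C(OC)=C(OC)O[Si](C)(C)C | intermediate
8 | methyl (5R)-5-(trimethylsilyloxy)hex-2-ynoate | C[C@@H](O[Si](C)(C)C)CC#CC(=O)OC | intermediate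
9 | methyl 5,6-dimethoxy-4,6-bis(trimethylsilyloxy)-2-[(2R)-2-(trimethylsilyloxy)propyl]cyclohexa-1,4-diene-1-carboxylate (C6 epimers) | COC(=O)C1=C(C[C@@H](C)O[Si](C)(C)C)CC(O[Si](C)(C)C)=C(OC)C1(OC)O[Si](C)(C)C | intermediate
10 | methyl 2,4-dihydroxy-6-[(2R)-2-hydroxypropyl]-3-methoxybenzoate | COC(=O)c1c(O)c(OC)c(O)cc1C[C@@H](C)O | intermediate
11 | (3R)-6,8-dihydroxy-7-methoxy-3-methylisochroman-1-one | COc1c(O)cc2c(c1O)C(=O)O[C@H](C)C2 | intermediate
12 | (3R)-6,8-bis(tert-butyldimethylsilyloxy)-7-methoxy-3-methylisochroman-1-one | COc1c(O[Si](C)(C)C(C)(C)C)cc2c(c1O[Si](C)(C)C(C)(C)C)C(=O)O[C@H](C)C2 | intermediate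
13 | (3R)-8-hydroxy-7-methoxy-3-methyl-1-oxoisochroman-6-yl acetate | COc1c(OC(C)=O)cc2c(c1O)C(=O)O[C@H](C)C2 | intermediate
14 | (3R)-8-(tert-butyldimethylsilyloxy)-7-methoxy-3-methyl-1-oxoisochroman-6-yl acetate | COc1c(OC(C)=O)cc2c(c1O[Si](C)(C)C(C)(C)C)C(=O)O[C@H](C)C2 | intermediate
15 | (3R)-8-(tert-butyldimethylsilyloxy)-7-methoxy-3-methyl-1,4-dioxoisochroman-6-yl acetate | COc1c(OC(C)=O)cc2c(c1O[Si](C)(C)C(C)(C)C)C(=O)O[C@H](C)C2=O | intermediate
16 | (3R,4S)-6,8-bis(tert-butyldimethylsilyloxy)-4-{[(3R)-8-(tert-butyldimethylsilyloxy)-7-methoxy-3-methyl-1,4-dioxoisochroman-6-yl]oxy}-7-methoxy-3-methylisochroman-1-one | COc1c(O[Si](C)(C)C(C)(C)C)cc2c(c1O[Si](C)(C)C(C)(C)C)C(=O)O[C@H](C)[C@H]2Oc1cc2c(c(O[Si](C)(C)C(C)(C)C)c1OC)C(=O)O[C@H](C)C2=O | intermediate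
17 | (3R,4S)-6,8-bis(tert-butyldimethylsilyloxy)-4-{[(3R,4R)-8-(tert-butyldimethylsilyloxy)-4-hydroxy-7-methoxy-3-methyl-1-oxoisochroman-6-yl]oxy}-7-methoxy-3-methylisochroman-1-one | COc1c(O[Si](C)(C)C(C)(C)C)cc2c(c1O[Si](C)(C)C(C)(C)C)C(=O)O[C@H](C)[C@H]2Oc1cc2c(c(O[Si](C)(C)C(C)(C)C)c1OC)C(=O)O[C@H](C)[C@@H]2O | intermediate
18 | (3R,4S)-6,8-dihydroxy-4-{[(3R,4R)-4,8-dihydroxy-7-methoxy-3-methyl-1-oxoisochroman-6-yl]oxy}-7-methoxy-3-methylisochroman-1-one (CNP0139537.4) | COc1c(O)cc2c(c1O)C(=O)O[C@H](C)[C@H]2Oc1cc2c(c(O)c1OC)C(=O)O[C@H](C)[C@@H]2O | target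

## Step count and risks

Total step count: 10. Longest linear sequence: 8 (steps 2, 3, 4, 6, 7, 8, 9, 10).

**Most likely to fail, first: step 8.** The dione 15 is enolisable and could be deprotonated by the copper tert-butoxide, methyl radicals from β-scission of tert-butoxyl could methylate the aryloxide, and capture of the hindered secondary radical may be slow. The fallback replaces the radical relay by an ionic substitution with inversion. It sets out from 12 and 15. Oxidation of 12 under the step 7 conditions gives (3R)-6,8-bis(tert-butyldimethylsilyloxy)-7-methoxy-3-methylisochroman-1,4-dione F1. Reduction of F1 under the step 9 conditions gives the cis alcohol (3R,4R)-6,8-bis(tert-butyldimethylsilyloxy)-4-hydroxy-7-methoxy-3-methylisochroman-1-one F2. Mild methanolysis of 15 (K2CO3 cat., MeOH, 0 °C) gives the phenol (3R)-8-(tert-butyldimethylsilyloxy)-6-hydroxy-7-methoxy-3-methylisochroman-1,4-dione F3. Mitsunobu coupling of F2 with F3 (PPh3, DIAD, PhMe, 0 °C) inverts C4 and comes back to the route at 16.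

**Second: step 4.** The tetra-oxygenated diene 7 is thermally fragile and the β-alkyl ynoate is a sluggish dienophile. The fallback builds the arene by directed metalation instead of cycloaddition. It sets out from 2 and the new starting material resorcinol F4.
- MOMCl and iPr2NEt give 1,3-bis(methoxymethoxy)benzene F5.
- n-BuLi, then B(OMe)3, then H2O2/NaOH give 2,6-bis(methoxymethoxy)phenol F6.
- MeI and K2CO3 give 2-methoxy-1,3-bis(methoxymethoxy)benzene F7.
- n-BuLi/TMEDA then ClC(O)NEt2 give N,N-diethyl-3-methoxy-2,4-bis(methoxymethoxy)benzamide F8.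
- s-BuLi/TMEDA at −78 °C (lithiation ortho to the amide), then 2 and BF3·OEt2, give N,N-diethyl-6-[(2R)-2-hydroxypropyl]-3-methoxy-2,4-bis(methoxymethoxy)benzamide F9.
- HCl/MeOH followed by TsOH in hot toluene removes both acetals and lactonises, coming back to the route at 11.

**Third: step 7.** Over-oxidation at C3 or of the electron-rich ring is possible, and the dione is sensitive. The fallback reaches the ketone by halogenation and ionic oxidation instead of direct C–H oxygenation. It sets out from 14. Wohl–Ziegler bromination (NBS, AIBN cat., PhCF3, 80 °C) gives (3R)-4-bromo-8-(tert-butyldimethylsilyloxy)-7-methoxy-3-methyl-1-oxoisochroman-6-yl acetate F10 as a C4 epimer mixture. Silver-assisted Kornblum oxidation (AgBF4, DMSO, rt; then Et3N) comes back to the route at 15.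

## Further compounds

F1 | step 8 | (3R)-6,8-bis(tert-butyldimethylsilyloxy)-7-methoxy-3-methylisochroman-1,4-dione | COc1c(O[Si](C)(C)C(C)(C)C)cc2c(c1O[Si](C)(C)C(C)(C)C)C(=O)O[C@H](C)C2=O
F2 | step 8 | (3R,4R)-6,8-bis(tert-butyldimethylsilyloxy)-4-hydroxy-7-methoxy-3-methylisochroman-1-one | COc1c(O[Si](C)(C)C(C)(C)C)cc2c(c1O[Si](C)(C)C(C)(C)C)C(=O)O[C@H](C)[C@@H]2O
F3 | step 8 | (3R)-8-(tert-butyldimethylsilyloxy)-6-hydroxy-7-methoxy-3-methylisochroman-1,4-dione | COc1c(O)cc2c(c1O[Si](C)(C)C(C)(C)C)C(=O)O[C@H](C)C2=O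
F4 | step 4 | resorcinol | Oc1cccc(O)c1
F5 | step 4 | 1,3-bis(methoxymethoxy)benzene | COCOc1cccc(OCOC)c1
F6 | step 4 | 2,6-bis(methoxymethoxy)phenol | COCOc1cccc(OCOC)c1O
F7 | step 4 | 2-methoxy-1,3-bis(methoxymethoxy)benzene | COCOc1cccc(OCOC)c1OC
F8 | step 4 | N,N-diethyl-3-methoxy-2,4-bis(methoxymethoxy)benzamide | CCN(CC)C(=O)c1ccc(OCOC)c(OC)c1OCOC
F9 | step 4 | N,N-diethyl-6-[(2R)-2-hydroxypropyl]-3-methoxy-2,4-bis(methoxymethoxy)benzamide | CCN(CC)C(=O)c1c(C[C@@H](C)O)cc(OCOC)c(OC)c1OCOC
F10 | step 7 | (3R)-4-bromo-8-(tert-butyldimethylsilyloxy)-7-methoxy-3-methyl-1-oxoisochroman-6-yl acetate (C4 epimers) | COc1c(OC(C)=O)cc2c(c1O[Si](C)(C)C(C)(C)C)C(=O)O[C@H](C)C2Br
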